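**Retrosynthetic overview**
1. Only one ring is made: the 19-membered lactam, closed last at C3–C4 by a nickel-mediated radical coupling of a primary alkyl iodide (C4) with the (E)-β-iodomethacrylanilide (C3). The arene is bought as 3-bromophenol.
2. C4–C7 and C8=C9: Brown (Z)-γ-methoxyallylboration of a C7 enal (sets C6, C7); the enal comes from cross-metathesis with methacrolein.
3. Aryl–C15: Hoppe–Aggarwal lithiation–borylation of a C15 carbamate with an aryl boronate from Ir C–H borylation (sets C15); nitrogen enters late by Pd amination of the aryl bromide.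
4. C12–C13: Felkin addition of the Grignard reagent from (R)-3-bromo-2-methylpropan-1-ol (C14) to an α-silyloxy aldehyde (sets C12); C10/C11 come from (Z)-crotylboration of ethyl glyoxylate.

Assumption: (E)-3-iodo-2-methylprop-2-enoic acid and (R)-3-bromo-2-methylpropan-1-ol are taken as catalogue compounds; locants C1–C15 in late intermediates follow the target (C1 = amide carbonyl, C15 = benzylic carbon).

**Route**

Step 1
Reactants: 1 3-bromophenol
Product: 2 (3-bromophenoxy)triisopropylsilane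
Conditions: TIPSCl, imidazole, DMF, 25 °C
Reagents that add atoms: triisopropylsilyl chloride, CC(C)[Si](Cl)(C(C)C)C(C)C
Why: Phenol silylation gives a bulky, base-stable ether that leaves C5 as the only unhindered aromatic C–H.

Step 2
Reactants: 2 (3-bromophenoxy)triisopropylsilane
Product: 3 2-[3-bromo-5-(triisopropylsilyloxy)phenyl]-4,4,5,5-tetramethyl-1,3,2-dioxaborolane
Conditions: [Ir(OMe)(cod)]2 (1.5 mol%), 4,4′-di-tert-butyl-2,2′-bipyridine, B2pin2, hexane, 50 °C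
Reagents that add atoms: bis(pinacolato)diboron, CC1(C)OB(OC1(C)C)B1OC(C)(C)C(C)(C)O1
Why: Sterically controlled Ir-catalysed aromatic C–H borylation occurs only at the C–H meta to both substituents and leaves C–Br intact.

Step 3
Reactants: 4 (R)-3-bromo-2-methylpropan-1-ol
Product: 5 (R)-3-bromo-2-methylpropyl N,N-diisopropylcarbamate
Conditions: iPr2NCOCl, Et3N, CH2Cl2, reflux
Reagents that add atoms: N,N-diisopropylcarbamoyl chloride, CC(C)N(C(C)C)C(Cl)=O
Why: O-Carbamoylation installs the Hoppe carbamate that later directs lithiation at C15, while C14 comes unchanged from the chiral pool.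

Step 4
Reactants: 6 ethyl glyoxylate; 7 cis-but-2-ene
Product: 10 ethyl (2R,3S)-2-hydroxy-3-methylpent-4-enoate, via (Z)-crotylborane 8 (not isolated), via borinate 9 (not isolated)
Conditions: 7, KOtBu, n-BuLi, THF, −78 to −45 °C; (+)-Ipc2BOMe, −78 °C; BF3·OEt2; 6 (freshly distilled), −78 °C; then NaBO3·4H2O, THF/H2O, 25 °C
Reagents that add atoms: none
Why: Brown (Z)-crotylboration through a closed chair transition state gives the syn adduct, and the Ipc groups derived from (−)-α-pinene direct attack to the re face of the aldehyde, setting C10 (S) and C11 (R).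

Step 5
Reactants: 10 ethyl (2R,3S)-2-hydroxy-3-methylpent-4-enoate
Product: 11 ethyl (2R,3S)-2-(tert-butyldimethylsilyloxy)-3-methylpent-4-enoate
Conditions: TBSCl, imidazole, DMF, 25 °C
Reagents that add atoms: tert-butyldimethylsilyl chloride, CC(C)(C)[Si](C)(C)Cl
Why: Silylation gives a bulky, non-chelating α-oxygen substituent, as needed for Felkin control in step 7.

Step 6
Reactants: 11 ethyl (2R,3S)-2-(tert-butyldimethylsilyloxy)-3-methylpent-4-enoate
Product: 12 (2R,3S)-2-(tert-butyldimethylsilyloxy)-3-methylpent-4-enal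
Conditions: DIBAL-H (iBu2AlH), CH2Cl2, −78 °C; aq. potassium sodium tartrate
Reagents that add atoms: none
Why: DIBAL-H half-reduction of an α-silyloxy ester stops at the aldehyde at −78 °C because the tetrahedral aluminate is stable until work-up.

Step 7
Reactants: 5 (R)-3-bromo-2-methylpropyl N,N-diisopropylcarbamate; 12 (2R,3S)-2-(tert-butyldimethylsilyloxy)-3-methylpent-4-enal
Product: 14 (2S,4S,5R,6S)-5-(tert-butyldimethylsilyloxy)-4-hydroxy-2,6-dimethyloct-7-en-1-yl N,N-diisopropylcarbamate, via Grignard reagent 13 (not isolated)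
Conditions: 5, Mg turnings, THF, 25 °C; then 12, Et2O/THF, −78 °C; aq. NH4Cl
Reagents that add atoms: none
Why: Grignard addition under polar Felkin–Anh control (C–OTBS bond anti to the nucleophile, no chelation) gives the 11,12-anti alcohol, i.e. C12 (S), with an expected dr near 5:1 and the minor epimer removed on silica.

Step 8
Reactants: 14 (2S,4S,5R,6S)-5-(tert-butyldimethylsilyloxy)-4-hydroxy-2,6-dimethyloct-7-en-1-yl N,N-diisopropylcarbamate
Product: 15 (2S,4S,5R,6S)-5-(tert-butyldimethylsilyloxy)-4-methoxy-2,6-dimethyloct-7-en-1-yl N,N-diisopropylcarbamate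
Conditions: Me3OBF4, 1,8-bis(dimethylamino)naphthalene, 4 Å MS, CH2Cl2, 25 °C
Reagents that add atoms: trimethyloxonium tetrafluoroborate, C[O+](C)C.F[B-](F)(F)F
Why: Meerwein O-methylation under non-basic conditions avoids the 1,2-silyl migration that an alkoxide next to the OTBS group would undergo.

Step 9
Reactants: 15 (2S,4S,5R,6S)-5-(tert-butyldimethylsilyloxy)-4-methoxy-2,6-dimethyloct-7-en-1-yl N,N-diisopropylcarbamate; 3 2-[3-bromo-5-(triisopropylsilyloxy)phenyl]-4,4,5,5-tetramethyl-1,3,2-dioxaborolane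
Product: 18 2-[(1R,2S,4S,5R,6S)-1-[3-bromo-5-(triisopropylsilyloxy)phenyl]-5-(tert-butyldimethylsilyloxy)-4-methoxy-2,6-dimethyloct-7-en-1-yl]-4,4,5,5-tetramethyl-1,3,2-dioxaborolane, via lithiated carbamate 16 (not isolated), via boronate complex 17 (not isolated)
Conditions: s-BuLi, (−)-sparteine, Et2O, −78 °C, 5 h; then 3, −78 °C; then MgBr2·OEt2, reflux
Reagents that add atoms: none
Why: Hoppe–Aggarwal lithiation–borylation: s-BuLi/(−)-sparteine removes the pro-S proton at C15, borylation occurs with retention and 1,2-aryl migration with inversion expels the carbamate, so the C–B bond has the configuration that gives the (15R)-alcohol on oxidation.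

Step 10
Reactants: 18 2-[(1R,2S,4S,5R,6S)-1-[3-bromo-5-(triisopropylsilyloxy)phenyl]-5-(tert-butyldimethylsilyloxy)-4-methoxy-2,6-dimethyloct-7-en-1-yl]-4,4,5,5-tetramethyl-1,3,2-dioxaborolane; 19 methacrolein
Product: 20 (2E,4S,5R,6S,8S,9R)-9-[3-bromo-5-(triisopropylsilyloxy)phenyl]-5-(tert-butyldimethylsilyloxy)-6-methoxy-2,4,8-trimethyl-9-(4,4,5,5-tetramethyl-1,3,2-dioxaborolan-2-yl)non-2-enal
Conditions: 19 (10 equiv), second-generation Hoveyda–Grubbs catalyst RuCl2(H2IMes)(=CH-C6H4-2-OiPr) (10 mol%), CH2Cl2, 40 °C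
Reagents that add atoms: none
Why: Olefin cross-metathesis of the monosubstituted alkene with methacrolein gives the thermodynamically preferred (E)-trisubstituted enal (C8=C9) and leaves the benzylic boronic ester untouched.

Step 11
Reactants: 20 (2E,4S,5R,6S,8S,9R)-9-[3-bromo-5-(triisopropylsilyloxy)phenyl]-5-(tert-butyldimethylsilyloxy)-6-methoxy-2,4,8-trimethyl-9-(4,4,5,5-tetramethyl-1,3,2-dioxaborolan-2-yl)non-2-enal; 21 allyl methyl ether
Product: 24 (1R,2S,4S,5R,6S,7E,9S,10S)-1-[3-bromo-5-(triisopropylsilyloxy)phenyl]-5-(tert-butyldimethylsilyloxy)-4,10-dimethoxy-2,6,8-trimethyldodeca-7,11-diene-1,9-diol, via (Z)-methoxyallylborane 22 (not isolated), via borinate 23 (not isolated)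
Conditions: 21, s-BuLi, THF, −78 °C; (+)-Ipc2BOMe; BF3·OEt2; 20, −78 °C; then NaBO3·4H2O, THF/H2O, 25 °C
Reagents that add atoms: sodium perborate, [Na+].[Na+].O[B-]1(O)OO[B-](O)(O)OO1
Why: Brown (Z)-γ-methoxyallylboration (chair transition state, syn adduct, re-face attack under Ipc control) sets C6 (S) and C7 (S), and the perborate work-up oxidises the benzylic C–B bond to the C15 alcohol with retention.

Step 12
Reactants: 24 (1R,2S,4S,5R,6S,7E,9S,10S)-1-[3-bromo-5-(triisopropylsilyloxy)phenyl]-5-(tert-butyldimethylsilyloxy)-4,10-dimethoxy-2,6,8-trimethyldodeca-7,11-diene-1,9-diol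
Product: 26 (1R,2S,4S,5R,6S,7E,9S,10S)-1-[3-amino-5-(triisopropylsilyloxy)phenyl]-5-(tert-butyldimethylsilyloxy)-4,10-dimethoxy-2,6,8-trimethyldodeca-7,11-diene-1,9-diol, via N-silylated aniline 25 (not isolated)
Conditions: Pd(dba)2 (5 mol%), P(tBu)3 (5 mol%), LiN(SiMe3)2 (4 equiv), toluene, 25–50 °C; then 1 M HCl, THF, 0 °C
Reagents that add atoms: lithium bis(trimethylsilyl)amide, [Li]N([Si](C)(C)C)[Si](C)(C)C
Why: Buchwald–Hartwig amination with LiN(SiMe3)2 as ammonia surrogate converts the only aryl halide into the aniline, with the two alcohols carried as lithium alkoxides.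

Step 13
Reactants: 26 (1R,2S,4S,5R,6S,7E,9S,10S)-1-[3-amino-5-(triisopropylsilyloxy)phenyl]-5-(tert-butyldimethylsilyloxy)-4,10-dimethoxy-2,6,8-trimethyldodeca-7,11-diene-1,9-diol; 27 (E)-3-iodo-2-methylprop-2-enoic acid
Product: 29 (E)-N-[3-[(1R,2S,4S,5R,6S,7E,9S,10S)-5-(tert-butyldimethylsilyloxy)-1,9-dihydroxy-4,10-dimethoxy-2,6,8-trimethyldodeca-7,11-dienyl]-5-(triisopropylsilyloxy)phenyl]-3-iodo-2-methylprop-2-enamide, via acid chloride 28 (not isolated)
Conditions: 27, (COCl)2, cat. DMF, CH2Cl2, 0–25 °C; then 26, pyridine, CH2Cl2, −20 °C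
Reagents that add atoms: none
Why: Chemoselective N-acylation, since the aniline is far more nucleophilic than the two hindered secondary alcohols at −20 °C, and the (E) geometry of the acid is carried over.

Step 14
Reactants: 29 (E)-N-[3-[(1R,2S,4S,5R,6S,7E,9S,10S)-5-(tert-butyldimethylsilyloxy)-1,9-dihydroxy-4,10-dimethoxy-2,6,8-trimethyldodeca-7,11-dienyl]-5-(triisopropylsilyloxy)phenyl]-3-iodo-2-methylprop-2-enamide
Product: 31 (E)-N-[3-[(1R,2S,4S,5R,6S,7E,9S,10S)-5-(tert-butyldimethylsilyloxy)-1,9-dihydroxy-12-iodo-4,10-dimethoxy-2,6,8-trimethyldodec-7-enyl]-5-(triisopropylsilyloxy)phenyl]-3-iodo-2-methylprop-2-enamide, via alkylborane 30 (not isolated)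
Conditions: 9-BBN (4 equiv), THF, 0–25 °C; then NaOMe, I2, MeOH/THF, 0 °C
Reagents that add atoms: iodine, [I][I]
Why: 9-BBN hydroborates only the monosubstituted C4=C5 alkene with anti-Markovnikov selectivity, and Brown–Kabalka iodinolysis of the primary C–B bond gives the C4 iodide.

Step 15
Reactants: 31 (E)-N-[3-[(1R,2S,4S,5R,6S,7E,9S,10S)-5-(tert-butyldimethylsilyloxy)-1,9-dihydroxy-12-iodo-4,10-dimethoxy-2,6,8-trimethyldodec-7-enyl]-5-(triisopropylsilyloxy)phenyl]-3-iodo-2-methylprop-2-enamide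
Product: 32 11-O-tert-butyldimethylsilyl-18-O-triisopropylsilyl ether of the target macrolactam (2E,6S,7S,8E,10S,11R,12S,14S,15R)
Conditions: Ni(cod)2 (2.0 equiv), 4,4′-di-tert-butyl-2,2′-bipyridine (2.2 equiv), DMA/THF, 31 added by syringe pump over 12 h (final 1 mM), 25 °C
Reagents that add atoms: none
Why: Proposed new method: intramolecular version of the nickel/bipyridine reductive cross-electrophile coupling of alkenyl with alkyl halides, in which zerovalent nickel inserts into the C3–I bond with retention of the (E) geometry, a low-valent nickel species abstracts iodine from C4 to give the primary alkyl radical, this radical is captured by the tethered alkenyl–nickel centre (estimated effective molarity near 0.02 M, which should outrun 5-exo attack on C8=C9) and trivalent nickel reductively eliminates the C3–C4 bond to close the 19-membered ring; the closest known reactions are the intermolecular Ni-catalysed vinyl halide/alkyl halide reductive coupling and stoichiometric zerovalent-nickel macrocyclisations.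

Step 16
Reactants: 32 11-O-tert-butyldimethylsilyl-18-O-triisopropylsilyl ether of the target macrolactam
Product: 33 target macrolactam CNP0366451.1 (2E,6S,7S,8E,10S,11R,12S,14S,15R)
Conditions: HF·pyridine, pyridine, THF, 0–25 °C
Reagents that add atoms: none
Why: Fluoride-mediated global desilylation cleaves the aryl and the secondary silyl ether without affecting the enamide or the allylic and benzylic alcohols.

**Compound list**
1 | 3-bromophenol | Oc1cccc(Br)c1 | starting material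
2 | (3-bromophenoxy)triisopropylsilane | CC(C)[Si](Oc1cccc(Br)c1)(C(C)C)C(C)C | intermediate
3 | 2-[3-bromo-5-(triisopropylsilyloxy)phenyl]-4,4,5,5-tetramethyl-1,3,2-dioxaborolane | CC(C)[Si](Oc1cc(Br)cc(c1)B1OC(C)(C)C(C)(C)O1)(C(C)C)C(C)C | intermediate
4 | (R)-3-bromo-2-methylpropan-1-ol | BrC[C@H](C)CO | starting material
5 | (R)-3-bromo-2-methylpropyl N,N-diisopropylcarbamate | BrC[C@H](C)COC(=O)N(C(C)C)C(C)C | intermediate
6 | ethyl glyoxylate | CCOC(=O)C=O | starting material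
7 | cis-but-2-ene | C/C=C\C | starting material
8 | (Z)-but-2-enylbis(isopinocampheyl)borane, Ipc from (−)-α-pinene | C/C=C\CB([C@H]1C[C@H]2C[C@H](C2(C)C)[C@@H]1C)[C@H]1C[C@H]2C[C@H](C2(C)C)[C@@H]1C | intermediate
9 | O-bis(isopinocampheyl)boryl derivative of 10 | C=C[C@H](C)[C@@H](OB([C@H]1C[C@H]2C[C@H](C2(C)C)[C@@H]1C)[C@H]1C[C@H]2C[C@H](C2(C)C)[C@@H]1C)C(=O)OCC | intermediate
10 | ethyl (2R,3S)-2-hydroxy-3-methylpent-4-enoate | C=C[C@H](C)[C@@H](O)C(=O)OCC | intermediate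
11 | ethyl (2R,3S)-2-(tert-butyldimethylsilyloxy)-3-methylpent-4-enoate | C=C[C@H](C)[C@@H](O[Si](C)(C)C(C)(C)C)C(=O)OCC | intermediate
12 | (2R,3S)-2-(tert-butyldimethylsilyloxy)-3-methylpent-4-enal | C=C[C@H](C)[C@@H](O[Si](C)(C)C(C)(C)C)C=O | intermediate
13 | [(R)-3-(N,N-diisopropylcarbamoyloxy)-2-methylpropyl]magnesium bromide | Br[Mg]C[C@H](C)COC(=O)N(C(C)C)C(C)C | intermediate
14 | (2S,4S,5R,6S)-5-(tert-butyldimethylsilyloxy)-4-hydroxy-2,6-dimethyloct-7-en-1-yl N,N-diisopropylcarbamate | C=C[C@H](C)[C@@H](O[Si](C)(C)C(C)(C)C)[C@@H](O)C[C@H](C)COC(=O)N(C(C)C)C(C)C | intermediate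
15 | (2S,4S,5R,6S)-5-(tert-butyldimethylsilyloxy)-4-methoxy-2,6-dimethyloct-7-en-1-yl N,N-diisopropylcarbamate | C=C[C@H](C)[C@@H](O[Si](C)(C)C(C)(C)C)[C@@H](OC)C[C@H](C)COC(=O)N(C(C)C)C(C)C | intermediate
16 | (1S)-1-lithio derivative of 15 (sparteine-bound) | C=C[C@H](C)[C@@H](O[Si](C)(C)C(C)(C)C)[C@@H](OC)C[C@H](C)[C@H]([Li])OC(=O)N(C(C)C)C(C)C | intermediate
17 | lithium aryl(alkyl)pinacolboronate complex from 16 and 3 | [Li+].C=C[C@H](C)[C@@H](O[Si](C)(C)C(C)(C)C)[C@@H](OC)C[C@H](C)[C@H]([B-]1(OC(C)(C)C(C)(C)O1)c1cc(Br)cc(O[Si](C(C)C)(C(C)C)C(C)C)c1)OC(=O)N(C(C)C)C(C)C | intermediate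
18 | 2-[(1R,2S,4S,5R,6S)-1-[3-bromo-5-(triisopropylsilyloxy)phenyl]-5-(tert-butyldimethylsilyloxy)-4-methoxy-2,6-dimethyloct-7-en-1-yl]-4,4,5,5-tetramethyl-1,3,2-dioxaborolane | C=C[C@H](C)[C@@H](O[Si](C)(C)C(C)(C)C)[C@@H](OC)C[C@H](C)[C@@H](B1OC(C)(C)C(C)(C)O1)c1cc(Br)cc(O[Si](C(C)C)(C(C)C)C(C)C)c1 | intermediate
19 | methacrolein | CC(=C)C=O | starting material
20 | (2E,4S,5R,6S,8S,9R)-9-[3-bromo-5-(triisopropylsilyloxy)phenyl]-5-(tert-butyldimethylsilyloxy)-6-methoxy-2,4,8-trimethyl-9-(4,4,5,5-tetramethyl-1,3,2-dioxaborolan-2-yl)non-2-enal | O=C/C(C)=C/[C@H](C)[C@@H](O[Si](C)(C)C(C)(C)C)[C@@H](OC)C[C@H](C)[C@@H](B1OC(C)(C)C(C)(C)O1)c1cc(Br)cc(O[Si](C(C)C)(C(C)C)C(C)C)c1 | intermediate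
21 | allyl methyl ether | COCC=C | starting material
22 | (Z)-3-methoxyallylbis(isopinocampheyl)borane, Ipc from (−)-α-pinene | CO/C=C\CB([C@H]1C[C@H]2C[C@H](C2(C)C)[C@@H]1C)[C@H]1C[C@H]2C[C@H](C2(C)C)[C@@H]1C | intermediate
23 | C7-O-bis(isopinocampheyl)boryl, C15-pinacolboryl precursor of 24 | C=C[C@H](OC)[C@@H](OB([C@H]1C[C@H]2C[C@H](C2(C)C)[C@@H]1C)[C@H]1C[C@H]2C[C@H](C2(C)C)[C@@H]1C)/C(C)=C/[C@H](C)[C@@H](O[Si](C)(C)C(C)(C)C)[C@@H](OC)C[C@H](C)[C@@H](B1OC(C)(C)C(C)(C)O1)c1cc(Br)cc(O[Si](C(C)C)(C(C)C)C(C)C)c1 | intermediate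
24 | (1R,2S,4S,5R,6S,7E,9S,10S)-1-[3-bromo-5-(triisopropylsilyloxy)phenyl]-5-(tert-butyldimethylsilyloxy)-4,10-dimethoxy-2,6,8-trimethyldodeca-7,11-diene-1,9-diol | C=C[C@H](OC)[C@@H](O)/C(C)=C/[C@H](C)[C@@H](O[Si](C)(C)C(C)(C)C)[C@@H](OC)C[C@H](C)[C@@H](O)c1cc(Br)cc(O[Si](C(C)C)(C(C)C)C(C)C)c1 | intermediate
25 | N,N-bis(trimethylsilyl) derivative of 26 | C=C[C@H](OC)[C@@H](O)/C(C)=C/[C@H](C)[C@@H](O[Si](C)(C)C(C)(C)C)[C@@H](OC)C[C@H](C)[C@@H](O)c1cc(N([Si](C)(C)C)[Si](C)(C)C)cc(O[Si](C(C)C)(C(C)C)C(C)C)c1 | intermediate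
26 | (1R,2S,4S,5R,6S,7E,9S,10S)-1-[3-amino-5-(triisopropylsilyloxy)phenyl]-5-(tert-butyldimethylsilyloxy)-4,10-dimethoxy-2,6,8-trimethyldodeca-7,11-diene-1,9-diol | C=C[C@H](OC)[C@@H](O)/C(C)=C/[C@H](C)[C@@H](O[Si](C)(C)C(C)(C)C)[C@@H](OC)C[C@H](C)[C@@H](O)c1cc(N)cc(O[Si](C(C)C)(C(C)C)C(C)C)c1 | intermediate
27 | (E)-3-iodo-2-methylprop-2-enoic acid | OC(=O)/C(C)=C/I | starting material
28 | (E)-3-iodo-2-methylprop-2-enoyl chloride | ClC(=O)/C(C)=C/I | intermediate
29 | (E)-N-[3-[(1R,2S,4S,5R,6S,7E,9S,10S)-5-(tert-butyldimethylsilyloxy)-1,9-dihydroxy-4,10-dimethoxy-2,6,8-trimethyldodeca-7,11-dienyl]-5-(triisopropylsilyloxy)phenyl]-3-iodo-2-methylprop-2-enamide | C=C[C@H](OC)[C@@H](O)/C(C)=C/[C@H](C)[C@@H](O[Si](C)(C)C(C)(C)C)[C@@H](OC)C[C@H](C)[C@@H](O)c1cc(NC(=O)/C(C)=C/I)cc(O[Si](C(C)C)(C(C)C)C(C)C)c1 | intermediate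
30 | B-(C4-alkyl)-9-borabicyclo[3.3.1]nonane from 29 | B1(C2CCCC1CCC2)CC[C@H](OC)[C@@H](O)/C(C)=C/[C@H](C)[C@@H](O[Si](C)(C)C(C)(C)C)[C@@H](OC)C[C@H](C)[C@@H](O)c1cc(NC(=O)/C(C)=C/I)cc(O[Si](C(C)C)(C(C)C)C(C)C)c1 | intermediate
31 | (E)-N-[3-[(1R,2S,4S,5R,6S,7E,9S,10S)-5-(tert-butyldimethylsilyloxy)-1,9-dihydroxy-12-iodo-4,10-dimethoxy-2,6,8-trimethyldodec-7-enyl]-5-(triisopropylsilyloxy)phenyl]-3-iodo-2-methylprop-2-enamide | ICC[C@H](OC)[C@@H](O)/C(C)=C/[C@H](C)[C@@H](O[Si](C)(C)C(C)(C)C)[C@@H](OC)C[C@H](C)[C@@H](O)c1cc(NC(=O)/C(C)=C/I)cc(O[Si](C(C)C)(C(C)C)C(C)C)c1 | intermediate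
32 | 11-O-tert-butyldimethylsilyl-18-O-triisopropylsilyl ether of the target macrolactam (2E,6S,7S,8E,10S,11R,12S,14S,15R) | CO[C@H]1C[C@H](C)[C@@H](O)c2cc(O[Si](C(C)C)(C(C)C)C(C)C)cc(c2)NC(=O)/C(C)=C/CC[C@H](OC)[C@@H](O)/C(C)=C/[C@H](C)[C@H]1O[Si](C)(C)C(C)(C)C | intermediate
33 | target macrolactam CNP0366451.1: (2E,6S,7S,8E,10S,11R,12S,14S,15R), 6,12-dimethoxy, 7,11,15-trihydroxy, 2,8,10,14-tetramethyl, C15 and N on a 5-hydroxy-1,3-phenylene | CO[C@H]1C[C@H](C)[C@@H](O)c2cc(O)cc(c2)NC(=O)/C(C)=C/CC[C@H](OC)[C@@H](O)/C(C)=C/[C@H](C)[C@H]1O | target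

**Totals**
Total step count: 16. Longest linear sequence: 13 steps (steps 4 to 16, from ethyl glyoxylate).

**Three steps most likely to fail**

Step 15 (nickel ring closure; oligomers or 5-exo cyclisation of the C4 radical onto C8=C9 may win). The fallback sets out from diol 24 and keeps the radical C3–C4 coupling but makes it intermolecular, with ring closure at the aryl–N bond. Diol 24 is hydroborated and iodinated (9-BBN; I2, NaOMe) to the bromoaryl primary iodide (1R,2S,4S,5R,6S,7E,9S,10S)-1-[3-bromo-5-(triisopropylsilyloxy)phenyl]-5-(tert-butyldimethylsilyloxy)-12-iodo-4,10-dimethoxy-2,6,8-trimethyldodec-7-ene-1,9-diol F1. F1 is coupled at 0.2 M with (E)-3-iodo-2-methylprop-2-enamide F2 (3 equiv, from acid chloride 28 and NH3) using NiI2 (10 mol%), 4,4′-dimethoxy-2,2′-bipyridine, Zn dust, NaI and DMA. This gives the seco primary amide (2E,6S,7S,8E,10S,11R,12S,14S,15R)-15-[3-bromo-5-(triisopropylsilyloxy)phenyl]-11-(tert-butyldimethylsilyloxy)-7,15-dihydroxy-6,12-dimethoxy-2,8,10,14-tetramethylpentadeca-2,8-dienamide F3. An intramolecular copper-catalysed Goldberg N-arylation (CuI, N,N′-dimethylethylenediamine, K2CO3, toluene, 110 °C) then closes the ring and comes back to the route at macrolactam 32.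

Step 10 (cross-metathesis of an α-branched, β-silyloxy terminal alkene with methacrolein may stall). The fallback sets out from boronic ester 18 and replaces metathesis by olefination. Ozonolysis (O3, CH2Cl2/MeOH, −78 °C; PPh3) gives the aldehyde (2R,3R,4S,6S,7R)-7-[3-bromo-5-(triisopropylsilyloxy)phenyl]-3-(tert-butyldimethylsilyloxy)-4-methoxy-2,6-dimethyl-7-(4,4,5,5-tetramethyl-1,3,2-dioxaborolan-2-yl)heptanal F4. An (E)-selective Wittig reaction with Ph3P=C(CH3)CHO (toluene, 80 °C) comes back to the route at enal 20.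

Step 7 (substrate-controlled Felkin addition may give poor dr at C12). The fallback sets out from silyl ester 11 and sets C12 by reagent control. MeNHOMe·HCl and iPrMgCl (THF, −20 °C) give the Weinreb amide (2R,3S)-2-(tert-butyldimethylsilyloxy)-N-methoxy-N,3-dimethylpent-4-enamide F5. Grignard reagent 13 adds to it to give the ketone (2S,5R,6S)-5-(tert-butyldimethylsilyloxy)-2,6-dimethyl-4-oxooct-7-en-1-yl N,N-diisopropylcarbamate F6. Reduction with (R)-2-methyl-CBS-oxazaborolidine and BH3·SMe2 (toluene, −40 °C) comes back to the route at alcohol 14.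

**Further compounds**
F1 | step 15 | (1R,2S,4S,5R,6S,7E,9S,10S)-1-[3-bromo-5-(triisopropylsilyloxy)phenyl]-5-(tert-butyldimethylsilyloxy)-12-iodo-4,10-dimethoxy-2,6,8-trimethyldodec-7-ene-1,9-diol | ICC[C@H](OC)[C@@H](O)/C(C)=C/[C@H](C)[C@@H](O[Si](C)(C)C(C)(C)C)[C@@H](OC)C[C@H](C)[C@@H](O)c1cc(Br)cc(O[Si](C(C)C)(C(C)C)C(C)C)c1
F2 | step 15 | (E)-3-iodo-2-methylprop-2-enamide | NC(=O)/C(C)=C/I
F3 | step 15 | (2E,6S,7S,8E,10S,11R,12S,14S,15R)-15-[3-bromo-5-(triisopropylsilyloxy)phenyl]-11-(tert-butyldimethylsilyloxy)-7,15-dihydroxy-6,12-dimethoxy-2,8,10,14-tetramethylpentadeca-2,8-dienamide | NC(=O)/C(C)=C/CC[C@H](OC)[C@@H](O)/C(C)=C/[C@H](C)[C@@H](O[Si](C)(C)C(C)(C)C)[C@@H](OC)C[C@H](C)[C@@H](O)c1cc(Br)cc(O[Si](C(C)C)(C(C)C)C(C)C)c1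
F4 | step 10 | (2R,3R,4S,6S,7R)-7-[3-bromo-5-(triisopropylsilyloxy)phenyl]-3-(tert-butyldimethylsilyloxy)-4-methoxy-2,6-dimethyl-7-(4,4,5,5-tetramethyl-1,3,2-dioxaborolan-2-yl)heptanal | O=C[C@H](C)[C@@H](O[Si](C)(C)C(C)(C)C)[C@@H](OC)C[C@H](C)[C@@H](B1OC(C)(C)C(C)(C)O1)c1cc(Br)cc(O[Si](C(C)C)(C(C)C)C(C)C)c1
F5 | step 7 | (2R,3S)-2-(tert-butyldimethylsilyloxy)-N-methoxy-N,3-dimethylpent-4-enamide | C=C[C@H](C)[C@@H](O[Si](C)(C)C(C)(C)C)C(=O)N(C)OC
F6 | step 7 | (2S,5R,6S)-5-(tert-butyldimethylsilyloxy)-2,6-dimethyl-4-oxooct-7-en-1-yl N,N-diisopropylcarbamate | C=C[C@H](C)[C@@H](O[Si](C)(C)C(C)(C)C)C(=O)C[C@H](C)COC(=O)N(C(C)C)C(C)C
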